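The ratio to carry is the constant by which single product is lost over the constant by which it is made, and reagent cancels from the rates it compares.

    starting material + reagent → single product (k1 = 1.4 × 10⁻⁴ L mol⁻¹ s⁻¹)
    reagent + single product → bis adduct (k2 = 2.5 × 10⁻⁵ L mol⁻¹ s⁻¹)
    reagent + bis adduct → tris adduct (k3 = 1.4 × 10⁻⁴ L mol⁻¹ s⁻¹)
    reagent + single product → over-reaction product (k4 = 9.1 × 10⁻⁶ L mol⁻¹ s⁻¹)

| setting | noon | winter | midnight | summer |
|---|---|---|---|---|
| starting material | 0.071 M | 0.071 M | 0.071 M | 0.071 M |
| reagent | 0.0120 M | 0.0400 M | 0.100 M | 0.300 M |
| time | 5.0 d | 5.0 d | 5.0 d | 5.0 d |

- amount of single product at the end, in percent of the starting material charged for noon, winter, midnight, summer, in this order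
- how that number moves from the first to the last of them (falls all the way / hardly changes / rises, then falls / falls, then rises / rises all the way)

- "hardly changes" means that all values lie within two and a half points (for a concentration: within two and a half percent of the largest)
- run time (noon): 5.0 d

Minutes of the meeting. The kineticist opened. She said that [reagent] multiplies each rate that touches [single product], so it drops out when one rate is divided by another. She proposed to freeze s = 0.244, the sum of the constants of the two steps that consume single product over the constant of the step that makes it. This is a selectivity factor.

With x the fraction of starting material left, she integrated to a curve with no [reagent] in it. Single product, as a fraction of starting material charged, is (x^s − x)/(1 − s). Its peak is 63.5 %, at x = 15.5 %.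

The process chemist replied that the peak costs reagent: one for each starting material turned, one more for each single product lost. That came to 0.0750 M, and more once bis adduct goes on to tris adduct. Noon and winter charge less than that, so he placed them on the rising side. Midnight charges more.

The chair took summer. With reagent held at its summer charge, a pseudo-first-order view, starting material in summer has a half-life of 0.191 d, far shorter than the 5.0 d allowed. So she put summer past the peak, on the falling side.

For noon, the kineticist took the reagent as spent on starting material. That gives x = 83.1 % for noon, and the curve reads 16.5 % for noon.

The forecast gave 15.8 %, 44.8 %, 63 % and 11.7 %, shape rises, then falls, on the ground, for little reagent, that “the single product is capped by the reagent charged”, and its noon figure lies below the one reckoned here.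

The flask gave 15.8 %, 44.8 %, 62.9 % and 11.7 %, shape rises, then falls. At midnight 11.7 % of the starting material was left at the end, just past the peak's x, and the curve reads 62.9 % there. In summer, after 2.50 d, starting material stood at 0.272 %. The curve reads 30.9 % at that x, and single product stood at 31.0 %.

The constants are assumed; what happens was integrated by code.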